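**Plan**

1. Numbering: ring C1 (CH–O-angeloyl), C2 (CH–OH), C3 (C(CH3)OH), C4 (CHCl), C5 (CH2), C6 (CH bearing the side chain); side chain C7(=CH2)–C8(O-angeloyl)–C9–C10/C11 (epoxide). Cuts, in order: C10/C11 epoxide; both angelates; C7–C8; C4–Cl and C3–O (through a C3/C4 epoxide of a C3=C4 alkene); then ring bonds C6–C1 and C3–C2 together.
2. Enabling feature: C6 carries C7 at the carboxyl level, 1,4 across the ring from the methyl-bearing C3, with the cis-diol C1/C2 between them. This is the diene of methyl 6-methyl-2-oxo-2H-pyran-3-carboxylate (ring oxygen on the methyl carbon, lactone C=O as a traceless bridge) plus a cis-enediol ketal.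
3. Forward: pyranone; asymmetric inverse-demand [4+2] with 2,2-dimethyl-1,3-dioxole and CO2 loss (whole carbocycle with C7, CH3 and cis-diol); 1,4-reduction; bridged lactone C7/O–C2 (leaves only C1–OH free); C3/C4 epoxide, then chloride; C7 methyl ketone, alkenyl triflate, Ni/Cr coupling; angelates; side-chain epoxide.
4. Stereochemistry: C1/C2 (absolute) from the Cu(OTf)2–bis(oxazoline) catalyst in the cycloaddition; C6 by protonation anti to the dioxolane, locked by lactonisation; C3 by hydroxyl-directed epoxidation; C4 by anti opening; C8 by the chiral ligand on chromium; C10 by the Shi ketone.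

Key step: step 2

Remark: 2,2-dimethyl-1,3-dioxole, angelic anhydride and the L-series Shi ketone (1,2:4,5-di-O-isopropylidene-β-L-erythro-2,3-hexodiulo-2,6-pyranose) are taken as purchasable reagents.

**Route**

Step 1
Reactants: 1 (E)-4-methoxybut-3-en-2-one; 2 dimethyl malonate
Product: 3 methyl 6-methyl-2-oxo-2H-pyran-3-carboxylate
Conditions: NaOMe (0.2 equiv), MeOH, 0 °C to rt; then TsOH·H2O (cat.), toluene, reflux (MeOH distilled off)
Reagents that add atoms: none
Why: Addition–elimination of the malonate at the β-alkoxy enone, then lactonisation of the dienol onto one ester, is the standard condensation route to 3-carboalkoxy-2-pyranones; no stereocentre is formed.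

Step 2
Reactants: 3 methyl 6-methyl-2-oxo-2H-pyran-3-carboxylate; 4 2,2-dimethyl-1,3-dioxole
Product: 6 methyl (3aS,7aR)-2,2,7-trimethyl-3a,7a-dihydro-1,3-benzodioxole-4-carboxylate, via endo bicyclic lactone 5 (not isolated)
Conditions: Cu(OTf)2 (10 mol%), 2,2'-isopropylidenebis(4-tert-butyl-2-oxazoline) (11 mol%, one enantiomer, chosen to give 6), 4 Å MS, CH2Cl2, −20 °C to rt; filtration through silica; toluene, 90 °C
Reagents that add atoms: none
Why: Inverse-electron-demand [4+2] cycloaddition: the electron-poor pyranone diene, further activated by bidentate binding of its lactone and ester carbonyls to divalent copper, adds the electron-rich enediol ketal suprafacially at both diene termini, so ring bonds C6–C1 and C3–C2 form together; the closest known reaction type is the Cu(OTf)2–bis(oxazoline)-catalysed cycloaddition of 3-carboalkoxy-2-pyranones with enol ethers. The closure is a concerted, asynchronous six-ring formation that also creates the 2-oxabicyclo[2.2.2]octenone; warming then expels CO2 by retro-[4+2] and leaves the cyclohexa-1,3-diene with the C3=C4 alkene where the chlorohydrin is needed. The two carbinol centres are cis because the dienophile is a cis-alkene held in a five-membered ring; their absolute sense comes from the ligand, which screens one face of the chelated pyranone, combined with the endo orientation of the dioxole oxygens (an orientation assigned by analogy with enol ethers). The two bridgehead centres are fixed by the suprafacial addition but are erased on purpose with the loss of CO2, so only face and endo/exo selectivity count, and regiochemistry is no issue because the dienophile is symmetric. The step needs the methyl-bearing diene terminus to accept a bond, which the ester activation and the small, flat dienophile should allow.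

Step 3
Reactants: 6 methyl (3aS,7aR)-2,2,7-trimethyl-3a,7a-dihydro-1,3-benzodioxole-4-carboxylate
Product: 7 methyl (3aS,4S,7aR)-2,2,7-trimethyl-3a,4,5,7a-tetrahydro-1,3-benzodioxole-4-carboxylate (ester cis to both ring oxygens)
Conditions: [(Ph3P)CuH]6 (5 mol%), PhMe2SiH (1.5 equiv), t-BuOH (1.5 equiv), toluene, 0 °C to rt
Reagents that add atoms: none
Why: Stryker-type conjugate (1,4-) reduction with the hydride of [(Ph3P)CuH]6 puts hydride on the unsubstituted β-carbon, not on the methyl-bearing δ-carbon, and t-BuOH should protonate the copper enolate on the face opposite the pseudoaxial allylic C–O bond of the dioxolane (kinetic protonation), placing the ester cis to the oxygens.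

Step 4
Reactants: 7 methyl (3aS,4S,7aR)-2,2,7-trimethyl-3a,4,5,7a-tetrahydro-1,3-benzodioxole-4-carboxylate
Product: 9 (1S,5R,8S)-8-hydroxy-4-methyl-6-oxabicyclo[3.2.1]oct-3-en-7-one, via diol ester 8 (not isolated)
Conditions: AcOH/H2O (4:1), 40 °C; then PPTS (cat.), toluene, 70 °C
Reagents that add atoms: none
Why: Acetal hydrolysis frees the cis-diol, and the ester, 1,3-cis to the allylic hydroxyl, closes to the bridged γ-lactone (no β-lactone to the neighbouring hydroxyl), which tells the two hydroxyls apart and locks the ester-bearing centre against epimerisation.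

Step 5
Reactants: 9 (1S,5R,8S)-8-hydroxy-4-methyl-6-oxabicyclo[3.2.1]oct-3-en-7-one
Product: 10 (1S,5R,8S)-8-(tert-butyldimethylsilyloxy)-4-methyl-6-oxabicyclo[3.2.1]oct-3-en-7-one
Conditions: TBSOTf, 2,6-lutidine, CH2Cl2, −78 to 0 °C
Reagents that add atoms: tert-butyldimethylsilyl triflate CC(C)(C)[Si](C)(C)OS(=O)(=O)C(F)(F)F
Why: Standard silylation of the only free hydroxyl (future C1–O); no stereocentre is touched.

Step 6
Reactants: 10 (1S,5R,8S)-8-(tert-butyldimethylsilyloxy)-4-methyl-6-oxabicyclo[3.2.1]oct-3-en-7-one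
Product: 11 (1S,5R,6S)-6-(tert-butyldimethylsilyloxy)-5-hydroxy-N-methoxy-N,4-dimethylcyclohex-3-ene-1-carboxamide
Conditions: Me(MeO)NH, i-PrMgCl, THF, −20 °C
Reagents that add atoms: N,O-dimethylhydroxylamine CNOC
Why: Aminolysis of the strained lactone by the chloromagnesium amide gives the Weinreb amide and releases the allylic hydroxyl; the α-centre is a bridgehead in the substrate and cannot enolise.

Step 7
Reactants: 11 (1S,5R,6S)-6-(tert-butyldimethylsilyloxy)-5-hydroxy-N-methoxy-N,4-dimethylcyclohex-3-ene-1-carboxamide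
Product: 12 (1S,2S,3S,4S,6R)-3-(tert-butyldimethylsilyloxy)-2-hydroxy-N-methoxy-N,1-dimethyl-7-oxabicyclo[4.1.0]heptane-4-carboxamide
Conditions: VO(acac)2 (5 mol%), t-BuOOH (1.5 equiv, decane), CH2Cl2, 0 °C to rt
Reagents that add atoms: tert-butyl hydroperoxide CC(C)(C)OO
Why: Vanadium-catalysed hydroxyl-directed epoxidation of a cyclic allylic alcohol delivers oxygen to the alkene face syn to the hydroxyl, which sets the tertiary C–O centre (C3) and the methyl orientation.

Step 8
Reactants: 12 (1S,2S,3S,4S,6R)-3-(tert-butyldimethylsilyloxy)-2-hydroxy-N-methoxy-N,1-dimethyl-7-oxabicyclo[4.1.0]heptane-4-carboxamide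
Product: 13 (1S,2S,3S,4S,5S)-2-(tert-butyldimethylsilyloxy)-5-chloro-3,4-dihydroxy-N-methoxy-N,4-dimethylcyclohexane-1-carboxamide
Conditions: ClTi(OiPr)3 (1.5 equiv), toluene, 0 °C to rt; aqueous tartrate work-up
Reagents that add atoms: chlorotitanium triisopropoxide CC(C)O[Ti](Cl)(OC(C)C)OC(C)C
Why: Titanium-mediated opening of a 2,3-epoxy alcohol at its distal carbon: the alkoxide-bound titanium activates the epoxide and chloride attacks the secondary carbon with inversion in the trans-diaxial (Fürst–Plattner) mode that keeps the large substituent equatorial, giving C4–Cl trans to the C3 hydroxyl.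

Step 9
Reactants: 13 (1S,2S,3S,4S,5S)-2-(tert-butyldimethylsilyloxy)-5-chloro-3,4-dihydroxy-N-methoxy-N,4-dimethylcyclohexane-1-carboxamide
Product: 14 (3aS,4S,6S,7S,7aS)-7-(tert-butyldimethylsilyloxy)-4-chloro-N-methoxy-N,2,2,3a-tetramethylhexahydro-1,3-benzodioxole-6-carboxamide
Conditions: 2-methoxypropene, PPTS (cat.), CH2Cl2, 0 °C to rt
Reagents that add atoms: 2-methoxypropene COC(C)=C
Why: Acetonide formation on the cis tertiary/secondary diol masks both hydroxyls, so the chlorohydrin cannot close back to the epoxide in the basic steps and the C2 hydroxyl is not acylated later.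

Step 10
Reactants: 14 (3aS,4S,6S,7S,7aS)-7-(tert-butyldimethylsilyloxy)-4-chloro-N-methoxy-N,2,2,3a-tetramethylhexahydro-1,3-benzodioxole-6-carboxamide
Product: 15 1-[(3aS,4S,6S,7S,7aS)-7-(tert-butyldimethylsilyloxy)-4-chloro-2,2,3a-trimethylhexahydro-1,3-benzodioxol-6-yl]ethanone
Conditions: MeMgBr (1.5 equiv), THF, −20 to 0 °C
Reagents that add atoms: methylmagnesium bromide C[Mg]Br
Why: Weinreb ketone synthesis: the chelated tetrahedral intermediate stops at the ketone stage and the ketone is only released on work-up, so the α-centre is not epimerised.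

Step 11
Reactants: 15 1-[(3aS,4S,6S,7S,7aS)-7-(tert-butyldimethylsilyloxy)-4-chloro-2,2,3a-trimethylhexahydro-1,3-benzodioxol-6-yl]ethanone
Product: 16 1-[(3aS,4S,6S,7S,7aS)-7-(tert-butyldimethylsilyloxy)-4-chloro-2,2,3a-trimethylhexahydro-1,3-benzodioxol-6-yl]ethenyl trifluoromethanesulfonate
Conditions: KHMDS (1.1 equiv), THF, −78 °C; then PhNTf2, −78 °C to −20 °C
Reagents that add atoms: N-phenylbis(trifluoromethanesulfonimide) O=S(=O)(N(c1ccccc1)S(=O)(=O)C(F)(F)F)C(F)(F)F
Why: Kinetic deprotonation at the methyl group, not at the hindered ring methine, followed by O-triflation gives the 2-alkenyl triflate and leaves the adjacent ring stereocentre untouched.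

Step 12
Reactants: 17 4-methylpent-3-en-1-ol
Product: 18 4-methylpent-3-enal
Conditions: Dess–Martin periodinane, NaHCO3, CH2Cl2, 0 °C; used crude
Reagents that add atoms: none
Why: Dess–Martin oxidation under buffered, neutral conditions should give the β,γ-unsaturated aldehyde without moving the double bond into conjugation.

Step 13
Reactants: 16 1-[(3aS,4S,6S,7S,7aS)-7-(tert-butyldimethylsilyloxy)-4-chloro-2,2,3a-trimethylhexahydro-1,3-benzodioxol-6-yl]ethenyl trifluoromethanesulfonate; 18 4-methylpent-3-enal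
Product: 19 (3S)-2-[(3aS,4S,6R,7S,7aS)-7-(tert-butyldimethylsilyloxy)-4-chloro-2,2,3a-trimethylhexahydro-1,3-benzodioxol-6-yl]-6-methylhepta-1,5-dien-3-ol
Conditions: CrCl2 (4 equiv), NiCl2 (5 mol%), chiral oxazoline–sulfonamide ligand (enantiomer that gives the 3S alcohol), Et3N, THF/DMF, rt
Reagents that add atoms: none
Why: Nozaki–Hiyama–Kishi coupling: nickel inserts into the alkenyl triflate, the alkenyl group passes to chromium and adds to the aldehyde to give the 2-substituted allylic alcohol, with the C8 configuration set by the chiral ligand on chromium (reagent control); ketal, silyl ether and alkyl chloride are inert.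

Step 14
Reactants: 19 (3S)-2-[(3aS,4S,6R,7S,7aS)-7-(tert-butyldimethylsilyloxy)-4-chloro-2,2,3a-trimethylhexahydro-1,3-benzodioxol-6-yl]-6-methylhepta-1,5-dien-3-ol
Product: 20 (3aS,4S,6R,7S,7aS)-4-chloro-6-[(3S)-3-hydroxy-6-methylhepta-1,5-dien-2-yl]-2,2,3a-trimethylhexahydro-1,3-benzodioxol-7-ol
Conditions: TBAF, AcOH (1 equiv), THF, 0 °C to rt
Reagents that add atoms: none
Why: Fluoride cleavage of the silyl ether, buffered with acetic acid so that no free alkoxide can displace the ring chloride, exposes exactly the two hydroxyls that are to be esterified.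

Step 15
Reactants: 20 (3aS,4S,6R,7S,7aS)-4-chloro-6-[(3S)-3-hydroxy-6-methylhepta-1,5-dien-2-yl]-2,2,3a-trimethylhexahydro-1,3-benzodioxol-7-ol; 21 angelic anhydride ((Z)-2-methylbut-2-enoic anhydride)
Product: 22 (3aS,4S,6R,7S,7aS)-4-chloro-2,2,3a-trimethyl-6-{(3S)-6-methyl-3-[(Z)-2-methylbut-2-enoyloxy]hepta-1,5-dien-2-yl}hexahydro-1,3-benzodioxol-7-yl (Z)-2-methylbut-2-enoate
Conditions: LiHMDS (2.2 equiv), THF, −78 °C; then 21 (3 equiv), −78 to 0 °C
Reagents that add atoms: none
Why: Acylation of the two lithium alkoxides by angelic anhydride installs both (Z)-2-methylbut-2-enoates in one operation without a nucleophilic acyl-transfer catalyst, the conditions under which angelate is not expected to isomerise to tiglate; the C2 and C3 hydroxyls are masked in the acetonide.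

Step 16
Reactants: 22 (3aS,4S,6R,7S,7aS)-4-chloro-2,2,3a-trimethyl-6-{(3S)-6-methyl-3-[(Z)-2-methylbut-2-enoyloxy]hepta-1,5-dien-2-yl}hexahydro-1,3-benzodioxol-7-yl (Z)-2-methylbut-2-enoate
Product: 23 (1S,2S,3S,4S,6R)-4-chloro-2,3-dihydroxy-3-methyl-6-{(3S)-6-methyl-3-[(Z)-2-methylbut-2-enoyloxy]hepta-1,5-dien-2-yl}cyclohexyl (Z)-2-methylbut-2-enoate
Conditions: 80% aq. AcOH, 50 °C
Reagents that add atoms: none
Why: Acid hydrolysis of the acetonide; the esters, the chloride and both alkenes should tolerate dilute acetic acid, and this step is placed before the acid-labile epoxide is made.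

Step 17
Reactants: 23 (1S,2S,3S,4S,6R)-4-chloro-2,3-dihydroxy-3-methyl-6-{(3S)-6-methyl-3-[(Z)-2-methylbut-2-enoyloxy]hepta-1,5-dien-2-yl}cyclohexyl (Z)-2-methylbut-2-enoate
Product: 24 (1S,2S,3S,4S,6R)-4-chloro-2,3-dihydroxy-3-methyl-6-{(3S)-4-[(2S)-3,3-dimethyloxiran-2-yl]-3-[(Z)-2-methylbut-2-enoyloxy]but-1-en-2-yl}cyclohexyl (Z)-2-methylbut-2-enoate
Conditions: L-series Shi ketone (1,2:4,5-di-O-isopropylidene-β-L-erythro-2,3-hexodiulo-2,6-pyranose, 1 equiv), Oxone, NaHCO3, Bu4NHSO4, MeCN/aq. Na2EDTA, 0 °C, pH about 8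
Reagents that add atoms: Oxone (active component potassium peroxymonosulfate) [K+].[O-]S(=O)(=O)OO
Why: Shi epoxidation: the chiral dioxirane attacks only the electron-rich trisubstituted alkene (the 1,1-disubstituted alkene next to an ester and the conjugated esters are far less reactive) through the spiro transition state, which with the L-series ketone should give the (S)-epoxide; the near-neutral pH keeps the chlorohydrin from closing.

**Compound list**

1 | (E)-4-methoxybut-3-en-2-one | CO/C=C/C(C)=O | starting material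
2 | dimethyl malonate | COC(=O)CC(=O)OC | starting material
3 | methyl 6-methyl-2-oxo-2H-pyran-3-carboxylate | COC(=O)C1=CC=C(C)OC1=O | intermediate
4 | 2,2-dimethyl-1,3-dioxole | CC1(C)OC=CO1 | starting material
5 | endo cycloadduct: methyl 1-methyl-3-oxo-7,8-(isopropylidenedioxy)-2-oxabicyclo[2.2.2]oct-5-ene-4-carboxylate, dioxolane oxygens syn to the C5=C6 bridge | COC(=O)[C@]12C=C[C@](C)(OC1=O)[C@H]3OC(C)(C)O[C@@H]23 | intermediate
6 | methyl (3aS,7aR)-2,2,7-trimethyl-3a,7a-dihydro-1,3-benzodioxole-4-carboxylate | COC(=O)C1=CC=C(C)[C@H]2OC(C)(C)O[C@@H]12 | intermediate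
7 | methyl (3aS,4S,7aR)-2,2,7-trimethyl-3a,4,5,7a-tetrahydro-1,3-benzodioxole-4-carboxylate | COC(=O)[C@H]1CC=C(C)[C@H]2OC(C)(C)O[C@@H]12 | intermediate
8 | methyl (1S,5R,6S)-5,6-dihydroxy-4-methylcyclohex-3-ene-1-carboxylate | COC(=O)[C@H]1CC=C(C)[C@@H](O)[C@H]1O | intermediate
9 | (1S,5R,8S)-8-hydroxy-4-methyl-6-oxabicyclo[3.2.1]oct-3-en-7-one | O=C1[C@H]2CC=C(C)[C@@H](O1)[C@H]2O | intermediate
10 | (1S,5R,8S)-8-(tert-butyldimethylsilyloxy)-4-methyl-6-oxabicyclo[3.2.1]oct-3-en-7-one | O=C1[C@H]2CC=C(C)[C@@H](O1)[C@H]2O[Si](C)(C)C(C)(C)C | intermediate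
11 | (1S,5R,6S)-6-(tert-butyldimethylsilyloxy)-5-hydroxy-N-methoxy-N,4-dimethylcyclohex-3-ene-1-carboxamide | CON(C)C(=O)[C@H]1CC=C(C)[C@@H](O)[C@H]1O[Si](C)(C)C(C)(C)C | intermediate
12 | (1S,2S,3S,4S,6R)-3-(tert-butyldimethylsilyloxy)-2-hydroxy-N-methoxy-N,1-dimethyl-7-oxabicyclo[4.1.0]heptane-4-carboxamide | CON(C)C(=O)[C@H]1C[C@H]2O[C@@]2(C)[C@@H](O)[C@H]1O[Si](C)(C)C(C)(C)C | intermediate
13 | (1S,2S,3S,4S,5S)-2-(tert-butyldimethylsilyloxy)-5-chloro-3,4-dihydroxy-N-methoxy-N,4-dimethylcyclohexane-1-carboxamide | CON(C)C(=O)[C@H]1C[C@H](Cl)[C@@](C)(O)[C@@H](O)[C@H]1O[Si](C)(C)C(C)(C)C | intermediate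
14 | (3aS,4S,6S,7S,7aS)-7-(tert-butyldimethylsilyloxy)-4-chloro-N-methoxy-N,2,2,3a-tetramethylhexahydro-1,3-benzodioxole-6-carboxamide | CON(C)C(=O)[C@H]1C[C@H](Cl)[C@@]2(C)OC(C)(C)O[C@H]2[C@H]1O[Si](C)(C)C(C)(C)C | intermediate
15 | 1-[(3aS,4S,6S,7S,7aS)-7-(tert-butyldimethylsilyloxy)-4-chloro-2,2,3a-trimethylhexahydro-1,3-benzodioxol-6-yl]ethanone | CC(=O)[C@H]1C[C@H](Cl)[C@@]2(C)OC(C)(C)O[C@H]2[C@H]1O[Si](C)(C)C(C)(C)C | intermediate
16 | 1-[(3aS,4S,6S,7S,7aS)-7-(tert-butyldimethylsilyloxy)-4-chloro-2,2,3a-trimethylhexahydro-1,3-benzodioxol-6-yl]ethenyl trifluoromethanesulfonate | C=C(OS(=O)(=O)C(F)(F)F)[C@H]1C[C@H](Cl)[C@@]2(C)OC(C)(C)O[C@H]2[C@H]1O[Si](C)(C)C(C)(C)C | intermediate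
17 | 4-methylpent-3-en-1-ol | CC(C)=CCCO | starting material
18 | 4-methylpent-3-enal | CC(C)=CCC=O | intermediate
19 | (3S)-2-[(3aS,4S,6R,7S,7aS)-7-(tert-butyldimethylsilyloxy)-4-chloro-2,2,3a-trimethylhexahydro-1,3-benzodioxol-6-yl]-6-methylhepta-1,5-dien-3-ol | C=C([C@H](CC=C(C)C)O)[C@H]1C[C@H](Cl)[C@@]2(C)OC(C)(C)O[C@H]2[C@H]1O[Si](C)(C)C(C)(C)C | intermediate
20 | (3aS,4S,6R,7S,7aS)-4-chloro-6-[(3S)-3-hydroxy-6-methylhepta-1,5-dien-2-yl]-2,2,3a-trimethylhexahydro-1,3-benzodioxol-7-ol | C=C([C@H](CC=C(C)C)O)[C@H]1C[C@H](Cl)[C@@]2(C)OC(C)(C)O[C@H]2[C@H]1O | intermediate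
21 | angelic anhydride, (Z)-2-methylbut-2-enoic anhydride | C/C=C(/C)C(=O)OC(=O)/C(C)=C\C | starting material
22 | (3aS,4S,6R,7S,7aS)-4-chloro-2,2,3a-trimethyl-6-{(3S)-6-methyl-3-[(Z)-2-methylbut-2-enoyloxy]hepta-1,5-dien-2-yl}hexahydro-1,3-benzodioxol-7-yl (Z)-2-methylbut-2-enoate | C=C([C@H](CC=C(C)C)OC(=O)/C(C)=C\C)[C@H]1C[C@H](Cl)[C@@]2(C)OC(C)(C)O[C@H]2[C@H]1OC(=O)/C(C)=C\C | intermediate
23 | (1S,2S,3S,4S,6R)-4-chloro-2,3-dihydroxy-3-methyl-6-{(3S)-6-methyl-3-[(Z)-2-methylbut-2-enoyloxy]hepta-1,5-dien-2-yl}cyclohexyl (Z)-2-methylbut-2-enoate | C=C([C@H](CC=C(C)C)OC(=O)/C(C)=C\C)[C@H]1C[C@H](Cl)[C@@](C)(O)[C@@H](O)[C@H]1OC(=O)/C(C)=C\C | intermediate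
24 | (1S,2S,3S,4S,6R)-4-chloro-2,3-dihydroxy-3-methyl-6-{(3S)-4-[(2S)-3,3-dimethyloxiran-2-yl]-3-[(Z)-2-methylbut-2-enoyloxy]but-1-en-2-yl}cyclohexyl (Z)-2-methylbut-2-enoate (CNP0333703.2) | C=C([C@H](C[C@@H]1OC1(C)C)OC(=O)/C(C)=C\C)[C@H]1C[C@H](Cl)[C@@](C)(O)[C@@H](O)[C@H]1OC(=O)/C(C)=C\C | target

**Step count**

Total steps: 17. Longest linear sequence: 16 (steps 1–11 and 13–17; step 12 prepares the aldehyde).

**Steps most likely to fail, with fallbacks**

The three steps most likely to fail are steps 2, 3 and 13, in that order.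

Risk at step 2: the methyl-bearing diene terminus may react too slowly under the chiral catalyst, or the control of face and of endo/exo orientation may be too weak, so that the diene would form in low enantiomeric purity. The fallback for step 2 sets out from 3 and 4 and comes back to the route at 9. The cycloaddition is run thermally without catalyst (toluene, 100 °C), which should give 5 together with the enantiomeric cycloadduct F1 and then, after loss of CO2, 6 together with the enantiomeric diene ester F2 as a racemate. Steps 3 and 4 are run unchanged on this racemate and should give 7 together with the enantiomeric tetrahydro ester F3 first, then 8 together with the enantiomeric diol ester F4 in the flask, then 9 together with the enantiomeric hydroxy lactone F5 as the racemic alcohol. The secondary alcohol is resolved by lipase-catalysed acetylation (Candida antarctica lipase B, vinyl acetate, t-BuOMe), planned so that the unwanted antipode leaves as the lactone acetate F6 while 9 is recovered as the free alcohol; resolution thus replaces asymmetric catalysis.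

Risk at step 3: protonation of the enolate with too little facial preference, which would place part of the ester trans to the ring oxygens. The fallback for step 3 sets out from 6 and comes back to the route at 9. The reduction product is taken on as the mixture of 7 and the C-4 epimeric ester F7 without separation. Acetal hydrolysis as in step 4 should give 8 and the trans diol ester F8 that cannot lactonise. Heating the mixture with DBU (cat.) in toluene equilibrates the ester-bearing centre through the enolate, while 8 is drained irreversibly as lactone 9, so a thermodynamic funnel replaces kinetic protonation.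

Risk at step 13: weak control of the new carbinol centre by the chiral ligand on chromium with this hindered alkenyl triflate. The fallback for step 13 sets out from 16 and 18 and comes back to the route at 19. The coupling is run without chiral ligand (CrCl2, NiCl2 cat., DMF) and should give 19 together with the (3R)-epimeric alcohol F9 as a mixture. The mixture is oxidised with Dess–Martin periodinane to the 2-substituted enone F10 in which the carbinol centre is erased. Corey–Bakshi–Shibata reduction with (R)-1-methyl-3,3-diphenyltetrahydro-1H,3H-pyrrolo[1,2-c][1,3,2]oxazaborole and catecholborane (toluene, −78 °C), with the alkenyl group acting as the large substituent, should then give 19.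

Further compounds

F1 | step 2 | enantiomer of endo cycloadduct 5 | COC(=O)[C@@]12C=C[C@@](C)(OC1=O)[C@@H]3OC(C)(C)O[C@H]23
F2 | step 2 | methyl (3aR,7aS)-2,2,7-trimethyl-3a,7a-dihydro-1,3-benzodioxole-4-carboxylate (enantiomer of 6) | COC(=O)C1=CC=C(C)[C@@H]2OC(C)(C)O[C@H]12
F3 | step 2 | methyl (3aR,4R,7aS)-2,2,7-trimethyl-3a,4,5,7a-tetrahydro-1,3-benzodioxole-4-carboxylate (enantiomer of 7) | COC(=O)[C@@H]1CC=C(C)[C@@H]2OC(C)(C)O[C@H]12
F4 | step 2 | methyl (1R,5S,6R)-5,6-dihydroxy-4-methylcyclohex-3-ene-1-carboxylate (enantiomer of 8) | COC(=O)[C@@H]1CC=C(C)[C@H](O)[C@@H]1O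
F5 | step 2 | (1R,5S,8R)-8-hydroxy-4-methyl-6-oxabicyclo[3.2.1]oct-3-en-7-one (enantiomer of 9) | O=C1[C@@H]2CC=C(C)[C@H](O1)[C@@H]2O
F6 | step 2 | (1R,5S,8R)-4-methyl-7-oxo-6-oxabicyclo[3.2.1]oct-3-en-8-yl acetate (acetate of the enantiomer of 9) | O=C1[C@@H]2CC=C(C)[C@H](O1)[C@@H]2OC(C)=O
F7 | step 3 | methyl (3aS,4R,7aR)-2,2,7-trimethyl-3a,4,5,7a-tetrahydro-1,3-benzodioxole-4-carboxylate (C-4 epimer of 7) | COC(=O)[C@@H]1CC=C(C)[C@H]2OC(C)(C)O[C@@H]12
F8 | step 3 | methyl (1R,5R,6S)-5,6-dihydroxy-4-methylcyclohex-3-ene-1-carboxylate (trans diol ester) | COC(=O)[C@@H]1CC=C(C)[C@@H](O)[C@H]1O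
F9 | step 13 | (3R)-2-[(3aS,4S,6R,7S,7aS)-7-(tert-butyldimethylsilyloxy)-4-chloro-2,2,3a-trimethylhexahydro-1,3-benzodioxol-6-yl]-6-methylhepta-1,5-dien-3-ol | C=C([C@@H](CC=C(C)C)O)[C@H]1C[C@H](Cl)[C@@]2(C)OC(C)(C)O[C@H]2[C@H]1O[Si](C)(C)C(C)(C)C
F10 | step 13 | 2-[(3aS,4S,6R,7S,7aS)-7-(tert-butyldimethylsilyloxy)-4-chloro-2,2,3a-trimethylhexahydro-1,3-benzodioxol-6-yl]-6-methylhepta-1,5-dien-3-one | C=C(C(=O)CC=C(C)C)[C@H]1C[C@H](Cl)[C@@]2(C)OC(C)(C)O[C@H]2[C@H]1O[Si](C)(C)C(C)(C)C
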